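Reagent is counted first.

| setting | Friday's | Thursday's | Tuesday's | eta | gamma |
|---|---|---|---|---|---|
| substrate | 0.0050 M | 0.0050 M | 0.0083 M | 0.015 M | 0.0050 M |
| reagent | 5.25 mM | 5.25 mM | 5.25 mM | 5.25 mM | 5.25 mM |
| base | 0.044 mM | 0.084 mM | 0.10 mM | 0.0600 mM | 0.100 mM |
| remark | run made earlier | run made earlier | run made earlier |  |  |
| time |  |  |  | 4.0 min | 4.0 min |

- Friday's (time / min: target / %): 0.333: 34.9; 1.00: 51.7; 2.00: 52.2; 3.00: 51.9; 4.00: 52.0
- Thursday's (time / min: target / %): 0.833: 50.7; 1.50: 51.0; 2.50: 50.7; 3.00: 51.2; 4.00: 50.4
- Tuesday's (time / min: target / %): 0.333: 32.7; 1.00: 23.6; 2.00: 20.2; 3.00: 19.7; 4.00: 18.6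

(standard deviation of a reading: 0.3 percentage points)



* which one finishes higher in amount of target, in percent of the substrate charged ("neither" within 2 percentage points) (eta / gamma / neither)
* amount of target at the end, in percent of the substrate charged, eta
* amount of target at the end, in percent of the substrate charged, gamma

Friday's run has more reagent than substrate and stands flat near 52.0 %. Tuesday's run has more substrate than reagent: reagent is the limiting reagent there, and target sinks from 32.7 % to 18.6 %. So target is lost where substrate is in surplus.

My own reckoning supposes that each reagent makes one target and that each target lost takes one further substrate. With both consumed, the target still standing is the ceiling: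

ceiling = 2 × reagent − substrate

Substrate at 2 × reagent is the zero of this scale. Tuesday's ceiling is 2.20 mM, and its last reading, 1.54 mM, lies below that.

For eta, the bound from above is Tuesday's last amount, which would be 10.3 % of eta's charge. The bound from below is zero. Eta's ceiling is −4.50 mM, which is negative, so my reckoning puts eta near the bottom, with 4.50 mM of substrate left over.

Gamma's ceiling, 5.50 mM, lies above its charge of 0.0050 M and bounds nothing. Its base, 0.100 mM, lies beyond Thursday's 0.084 mM and Friday's 0.044 mM, so those runs do not enclose it. With equal substrate and reagent, Thursday's readings average 50.8 %, less than Friday's last reading. A straight line through these two readings reaches 50.3 % at gamma's base, so my bracket for gamma runs from about 50.3 % to 50.8 %.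

The forecast says gamma, with 5 % for eta and 50.5 % for gamma, both inside these brackets. For eta it stands above my reckoning: “With K≈0.39 per mM from Tuesday, target drops to about 0.7 mM, roughly 5%.”

    substrate + reagent + released group → target + 2 released group (k = 11700 /M²/s)
    substrate + reagent → target + released group (k = 0.767 /M/s)
    base + released group ⇌ salt, settled at all times (K = 9.90 × 10⁷ /M)
    substrate + target → side product (k = 10.0 /M/s)
    reagent ⇌ dormant form (K = 0.640, k = 0.00862 /s)
    crystals ⇌ released group, rate k6*(cs6 - [released group]) while solid is left; crystals form when [released group] > cs6 (solubility = 3.00 mM, k = 1.71 /s)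

Eta ends at 0.0402 % and gamma at 50.7 %, so gamma finishes higher. In eta, side product holds 69.7 % of the substrate, and 30.2 % remains as substrate, which is 4.54 mM against the ceiling's 4.50 mM. A neighbour flask, like gamma but charged with 0.0020 M of substrate, has a positive ceiling of 8.50 mM. It ends with 0 % of its substrate and 62.6 % target.

The data were generated by integration on assumed constants.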